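**Retrosynthetic overview**

- The target is cut at the aryl ketone into the N-methoxy-N-methylamide of the chromene propanoic acid and an aryllithium from bis-allylated 4-bromoresorcinol. Ring A is bought and attached last, and its two allyl ethers are removed under neutral conditions.
- Pyran ring C comes from a thermal propargyl ether Claisen / oxa-6π cascade of the O8a 1,1-dimethylpropargyl ether of a catechol. The C8 hydroxyl comes from Dakin oxidation of a C8 formyl group, after chelation-controlled cleavage of the neighbouring O8a methyl ether.
- Ring B comes from an Alder–Rickert exchange between methyl 3-(4-methoxycyclohexa-1,3-dien-1-yl)propanoate (Birch reduction of the para-alkylanisole, esterification, conjugation) and 6-methylhept-5-en-2-ynal (prenyl bromide plus propargyl alcohol, then oxidation), with loss of ethylene.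
- Feature used: in ring B the carbons C8a (O1), C8 (OH), C7 (prenyl) and C6 (side chain) are contiguous and fully substituted, while C4a and C5 carry hydrogen. C7 and C8 can therefore be delivered together as one disubstituted alkyne across C8a and C6 of a para-alkylanisole core that already holds O8a and the chain.
- Ring order: ring B in step 6, ring C in step 10, ring A introduced intact in step 13.

Key step: step 6

Remark: ring B is numbered as in 2H-chromene (O1, C2–C4, C4a, C5–C8, C8a) and the target has no stereocentre. The diene from step 3 is taken into step 6 as the equilibrium mixture with its unconjugated isomer, of which only the conjugated diene adds.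

**Route**

Step 1
Reactants: 1 3-(4-methoxyphenyl)propanoic acid
Product: 2 3-(4-methoxycyclohexa-1,4-dien-1-yl)propanoic acid
Conditions: Li, NH3 (l), THF, t-BuOH, −78 to −33 °C; NH4Cl; cold aq. NaH2PO4 (pH 5–6)
Reagents that add atoms: none
Why: Birch reduction, in which the lithium carboxylate is not reduced and the electron transfer–protonation sequence leaves the methoxy and alkyl groups on the two remaining double bonds, so the 2,5-dihydroanisole should result and survive the weakly acidic work-up.

Step 2
Reactants: 2 3-(4-methoxycyclohexa-1,4-dien-1-yl)propanoic acid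
Product: 3 methyl 3-(4-methoxycyclohexa-1,4-dien-1-yl)propanoate
Conditions: MeI, K2CO3, DMF, rt
Reagents that add atoms: iodomethane, CI
Why: SN2 O-alkylation of the potassium carboxylate under basic conditions, which leaves the acid-labile enol ether untouched.

Step 3
Reactants: 3 methyl 3-(4-methoxycyclohexa-1,4-dien-1-yl)propanoate
Product: 4 methyl 3-(4-methoxycyclohexa-1,3-dien-1-yl)propanoate
Conditions: RhCl(PPh3)3 (cat.), CHCl3 (filtered through basic alumina), reflux, argon
Reagents that add atoms: none
Why: Rhodium-hydride mediated 1,3-hydrogen shift (alkene isomerisation) under neutral conditions that spare ester and enol ether, which should favour the conjugated diene carrying both substituents on its termini.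

Step 4
Reactants: 5 propargyl alcohol; 6 prenyl bromide
Product: 7 6-methylhept-5-en-2-yn-1-ol
Conditions: CuI (cat.), K2CO3, Bu4NCl (cat.), DMF, rt
Reagents that add atoms: none
Why: Copper-catalysed allylation of a terminal alkyne, in which the copper acetylide of 5 displaces bromide at the primary carbon of 6 and gives the skipped enyne without protection of the hydroxyl.

Step 5
Reactants: 7 6-methylhept-5-en-2-yn-1-ol
Product: 8 6-methylhept-5-en-2-ynal
Conditions: activated MnO2 (excess), CH2Cl2, rt; used at once as a concentrated solution
Reagents that add atoms: none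
Why: MnO2 oxidation of an activated (propargylic) alcohol, which stops at the aldehyde and does not touch the trisubstituted alkene.

Step 6
Reactants: 4 methyl 3-(4-methoxycyclohexa-1,3-dien-1-yl)propanoate; 8 6-methylhept-5-en-2-ynal
Product: 10 methyl 3-[3-formyl-4-methoxy-2-(3-methylbut-2-enyl)phenyl]propanoate, via bicyclic adduct 9 (not isolated)
Conditions: 4 (1.5 equiv), BHT (cat.), 1,2-dichlorobenzene (about 2 M), sealed tube, 120 °C, then 180 °C
Reagents that add atoms: none
Why: A thermal normal-demand [4+2] cycloaddition, suprafacial on both partners, should join C8a to C8 and C6 to C7 and give bicyclo[2.2.2]octadiene 9, whose CH2–CH2 bridge then leaves as ethylene in a retro-[4+2] step driven by aromatisation (Alder–Rickert reaction). The closest known reaction type is the Alder–Rickert synthesis of ortho-methoxyaryl aldehydes, ketones and esters from 1-methoxycyclohexa-1,3-dienes and acetylenic carbonyl dienophiles; a β-substituted ynal with a diene substituted at both termini lies at the hindered end of that scope, hence the concentrated, two-temperature protocol. Ring B is closed by intermolecular [4+2] annulation onto the diene and made aromatic by cycloreversion, so the two sp3 carbons of the old ring are exchanged for C7 and C8, which arrive carrying prenyl and formyl. No stereocentre remains, because the two bridgehead centres of racemic 9 are destroyed when ethylene is lost. The step needs regioselectivity, and the methoxy group secures it: as the stronger donor it makes the remote diene terminus (future C6) the nucleophilic end, which bonds to the prenyl-bearing β-carbon of the ynal, so the formyl carbon ends up next to oxygen and the opposing, weaker bias of the alkyl group is outweighed. The isolated prenyl alkene is no dienophile, and BHT should suppress radical decay of the ynal.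

Step 7
Reactants: 10 methyl 3-[3-formyl-4-methoxy-2-(3-methylbut-2-enyl)phenyl]propanoate
Product: 11 methyl 3-[3-formyl-4-hydroxy-2-(3-methylbut-2-enyl)phenyl]propanoate
Conditions: MgI2·OEt2, toluene–Et2O, 60 °C; cold aq. NH4Cl/Na2S2O3
Reagents that add atoms: none
Why: Chelation-controlled ether cleavage, in which magnesium binds the formyl oxygen and the neighbouring methoxy oxygen and iodide removes the methyl group by SN2 attack; MgI2 is a far weaker Lewis acid than the boron halides and brings no protic acid, so the prenyl alkene beside the activated formyl group and the methyl ester should survive.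

Step 8
Reactants: 11 methyl 3-[3-formyl-4-hydroxy-2-(3-methylbut-2-enyl)phenyl]propanoate
Product: 13 methyl 3-[3,4-dihydroxy-2-(3-methylbut-2-enyl)phenyl]propanoate, via aryl formate 12 (not isolated)
Conditions: 30% aq. H2O2, Na2CO3, THF–H2O, 0 °C to rt, argon; aq. NaH2PO4 to pH 5
Reagents that add atoms: hydrogen peroxide, OO
Why: Dakin oxidation, in which hydroperoxide adds to the formyl group and the aryl group, made electron-rich by the ortho phenoxide, migrates to oxygen to give formate 12, which the carbonate medium cleaves; alkaline H2O2 is a nucleophilic oxidant that does not epoxidise the isolated prenyl alkene, and the mild base should limit ester hydrolysis.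

Step 9
Reactants: 13 methyl 3-[3,4-dihydroxy-2-(3-methylbut-2-enyl)phenyl]propanoate
Product: 14 methyl 3-[3-hydroxy-4-(2-methylbut-3-yn-2-yloxy)-2-(3-methylbut-2-enyl)phenyl]propanoate
Conditions: 3-chloro-3-methylbut-1-yne (1.2 equiv), K2CO3 (1.1 equiv), KI (cat.), CuI (cat.), acetone, 55 °C, argon
Reagents that add atoms: 3-chloro-3-methylbut-1-yne, CC(C)(Cl)C#C
Why: O-alkylation of a phenoxide by a tertiary propargylic chloride; O8a, flanked only by hydrogen on C4a, should be reached by the bulky electrophile far more easily than O8, which sits between O8a and the prenyl-bearing C7, and one equivalent of base should hold the reaction at mono-alkylation.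

Step 10
Reactants: 14 methyl 3-[3-hydroxy-4-(2-methylbut-3-yn-2-yloxy)-2-(3-methylbut-2-enyl)phenyl]propanoate
Product: 17 methyl 3-[8-hydroxy-2,2-dimethyl-7-(3-methylbut-2-enyl)-2H-chromen-6-yl]propanoate, via allenylphenol 15 (not isolated), via o-quinone methide 16 (not isolated)
Conditions: o-xylene, BHT (cat.), 140 °C, argon
Reagents that add atoms: none
Why: Aryl propargyl ether Claisen rearrangement to C4a (the only open ortho position of O8a) followed by enolisation should give 15, a 1,5-hydrogen shift should give 16, and oxa-6π electrocyclisation should close ring C, the gem-dimethyl group letting this standard 2,2-dimethylchromene cascade run at a temperature that the o-prenylphenol and the ester tolerate.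

Step 11
Reactants: 17 methyl 3-[8-hydroxy-2,2-dimethyl-7-(3-methylbut-2-enyl)-2H-chromen-6-yl]propanoate
Product: 18 3-[8-hydroxy-2,2-dimethyl-7-(3-methylbut-2-enyl)-2H-chromen-6-yl]-N-methoxy-N-methylpropanamide
Conditions: MeNH(OMe)·HCl, i-PrMgCl (excess), THF, −20 to 0 °C
Reagents that add atoms: N,O-dimethylhydroxylamine hydrochloride, CNOC.Cl
Why: Aminolysis of the methyl ester by the chloromagnesium amide of N,O-dimethylhydroxylamine (preparation of a Weinreb amide), the phenol being only deprotonated by an extra equivalent of the Grignard reagent.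

Step 12
Reactants: 19 4-bromoresorcinol
Product: 20 1-bromo-2,4-bis(prop-2-enyloxy)benzene
Conditions: allyl bromide, K2CO3, acetone, reflux
Reagents that add atoms: allyl bromide, C=CCBr
Why: Williamson ether synthesis; allyl ethers withstand the aryllithium at low temperature and can be removed at the end without acid, which the o-prenylphenol would not tolerate.

Step 13
Reactants: 20 1-bromo-2,4-bis(prop-2-enyloxy)benzene; 18 3-[8-hydroxy-2,2-dimethyl-7-(3-methylbut-2-enyl)-2H-chromen-6-yl]-N-methoxy-N-methylpropanamide
Product: 22 1-[2,4-bis(prop-2-enyloxy)phenyl]-3-[8-hydroxy-2,2-dimethyl-7-(3-methylbut-2-enyl)-2H-chromen-6-yl]propan-1-one, via aryllithium 21 (not isolated)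
Conditions: 20 (2.5 equiv), n-BuLi, THF, −78 °C; then 18 in THF, −78 to −40 °C; aq. NH4Cl
Reagents that add atoms: none
Why: Bromine–lithium exchange followed by Weinreb ketone synthesis, in which the chelated tetrahedral adduct prevents over-addition and collapses to the ketone on work-up; the first equivalent of 21 deprotonates the C8 hydroxyl, and keeping the mixture below −40 °C should stop the ortho-allyloxy aryllithium from cyclising or rearranging.

Step 14
Reactants: 22 1-[2,4-bis(prop-2-enyloxy)phenyl]-3-[8-hydroxy-2,2-dimethyl-7-(3-methylbut-2-enyl)-2H-chromen-6-yl]propan-1-one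
Product: 23 1-(2,4-dihydroxyphenyl)-3-[8-hydroxy-2,2-dimethyl-7-(3-methylbut-2-enyl)-2H-chromen-6-yl]propan-1-one
Conditions: Pd(PPh3)4 (cat.), morpholine, THF, rt, argon
Reagents that add atoms: none
Why: Tsuji–Trost deallylation, in which zerovalent palladium ionises each aryl allyl ether to a π-allyl complex of divalent palladium that morpholine intercepts, freeing both phenols under neutral conditions that should leave the C-bound prenyl group, the chromene and the ketone untouched.

**Compound list**

1 | 3-(4-methoxyphenyl)propanoic acid | COc1ccc(CCC(=O)O)cc1 | starting material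
2 | 3-(4-methoxycyclohexa-1,4-dien-1-yl)propanoic acid | COC1=CCC(CCC(=O)O)=CC1 | intermediate
3 | methyl 3-(4-methoxycyclohexa-1,4-dien-1-yl)propanoate | COC1=CCC(CCC(=O)OC)=CC1 | intermediate
4 | methyl 3-(4-methoxycyclohexa-1,3-dien-1-yl)propanoate | COC1=CC=C(CCC(=O)OC)CC1 | intermediate
5 | propargyl alcohol | OCC#C | starting material
6 | prenyl bromide | CC(C)=CCBr | starting material
7 | 6-methylhept-5-en-2-yn-1-ol | CC(C)=CCC#CCO | intermediate
8 | 6-methylhept-5-en-2-ynal | CC(C)=CCC#CC=O | intermediate
9 | methyl 3-[3-formyl-4-methoxy-2-(3-methylbut-2-enyl)bicyclo[2.2.2]octa-2,5-dien-1-yl]propanoate (racemic) | COC12CCC(CCC(=O)OC)(C=C1)C(CC=C(C)C)=C2C=O | intermediate (not isolated)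
10 | methyl 3-[3-formyl-4-methoxy-2-(3-methylbut-2-enyl)phenyl]propanoate | COc1ccc(CCC(=O)OC)c(CC=C(C)C)c1C=O | intermediate
11 | methyl 3-[3-formyl-4-hydroxy-2-(3-methylbut-2-enyl)phenyl]propanoate | COC(=O)CCc1ccc(O)c(C=O)c1CC=C(C)C | intermediate
12 | methyl 3-[3-(formyloxy)-4-hydroxy-2-(3-methylbut-2-enyl)phenyl]propanoate | COC(=O)CCc1ccc(O)c(OC=O)c1CC=C(C)C | intermediate (not isolated)
13 | methyl 3-[3,4-dihydroxy-2-(3-methylbut-2-enyl)phenyl]propanoate | COC(=O)CCc1ccc(O)c(O)c1CC=C(C)C | intermediate
14 | methyl 3-[3-hydroxy-4-(2-methylbut-3-yn-2-yloxy)-2-(3-methylbut-2-enyl)phenyl]propanoate | COC(=O)CCc1ccc(OC(C)(C)C#C)c(O)c1CC=C(C)C | intermediate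
15 | methyl 3-[3,4-dihydroxy-5-(3-methylbuta-1,2-dienyl)-2-(3-methylbut-2-enyl)phenyl]propanoate | COC(=O)CCc1cc(C=C=C(C)C)c(O)c(O)c1CC=C(C)C | intermediate (not isolated)
16 | methyl 3-[(3Z)-5-hydroxy-3-(3-methylbut-2-enylidene)-6-(3-methylbut-2-enyl)-4-oxocyclohexa-1,5-dien-1-yl]propanoate | COC(=O)CCC1=C/C(=C/C=C(C)C)C(=O)C(O)=C1CC=C(C)C | intermediate (not isolated)
17 | methyl 3-[8-hydroxy-2,2-dimethyl-7-(3-methylbut-2-enyl)-2H-chromen-6-yl]propanoate | COC(=O)CCc1cc2C=CC(C)(C)Oc2c(O)c1CC=C(C)C | intermediate
18 | 3-[8-hydroxy-2,2-dimethyl-7-(3-methylbut-2-enyl)-2H-chromen-6-yl]-N-methoxy-N-methylpropanamide | CON(C)C(=O)CCc1cc2C=CC(C)(C)Oc2c(O)c1CC=C(C)C | intermediate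
19 | 4-bromoresorcinol | Oc1ccc(Br)c(O)c1 | starting material
20 | 1-bromo-2,4-bis(prop-2-enyloxy)benzene | C=CCOc1ccc(Br)c(OCC=C)c1 | intermediate
21 | [2,4-bis(prop-2-enyloxy)phenyl]lithium | [Li]c1ccc(OCC=C)cc1OCC=C | intermediate (not isolated)
22 | 1-[2,4-bis(prop-2-enyloxy)phenyl]-3-[8-hydroxy-2,2-dimethyl-7-(3-methylbut-2-enyl)-2H-chromen-6-yl]propan-1-one | C=CCOc1ccc(C(=O)CCc2cc3C=CC(C)(C)Oc3c(O)c2CC=C(C)C)c(OCC=C)c1 | intermediate
23 | 1-(2,4-dihydroxyphenyl)-3-[8-hydroxy-2,2-dimethyl-7-(3-methylbut-2-enyl)-2H-chromen-6-yl]propan-1-one | CC(C)=CCc1c(CCC(=O)c2ccc(O)cc2O)cc2c(c1O)OC(C)(C)C=C2 | target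

**Step count and risk**

Total step count: 14. Longest linear sequence: 11 steps (steps 1, 2, 3, 6, 7, 8, 9, 10, 11, 13, 14).

Steps most likely to fail:

1. Step 6. The bimolecular cycloaddition onto a diene substituted at both termini may be outrun by thermal decay of the skipped enynal (propargyl–allenyl isomerisation, oligomerisation) or by disproportionation of the diene, so that little arene forms.
 Fallback: the substitution pattern is built on the intact anisole ring with the prenyl group introduced last. The path sets out from 1 and comes back at 14, so steps 6 to 9 are bypassed.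
 - Acid 1 is esterified (MeOH, H2SO4 cat.) to methyl 3-(4-methoxyphenyl)propanoate F1.
 - Rieche formylation (Cl2CHOMe, TiCl4, CH2Cl2, 0 °C) ortho to the methoxy group gives methyl 3-(3-formyl-4-methoxyphenyl)propanoate F2.
 - Chelation-controlled demethylation with BCl3 (CH2Cl2, −78 to 0 °C; no alkene is present yet) gives methyl 3-(3-formyl-4-hydroxyphenyl)propanoate F3.
 - The single phenol is alkylated with 3-chloro-3-methylbut-1-yne (K2CO3, KI, CuI cat., DMF, 65 °C) to methyl 3-[3-formyl-4-(2-methylbut-3-yn-2-yloxy)phenyl]propanoate F4.
 - Baeyer–Villiger oxidation with mCPBA (CH2Cl2; the alkyne is inert) gives methyl 3-[3-(formyloxy)-4-(2-methylbut-3-yn-2-yloxy)phenyl]propanoate F5, and K2CO3 in MeOH then frees methyl 3-[3-hydroxy-4-(2-methylbut-3-yn-2-yloxy)phenyl]propanoate F6.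
 - The sodium phenoxide of F6 (NaH, toluene) is C-alkylated with prenyl bromide 6 at C7, its only free ortho carbon, to give 14.

2. Step 9. Alkylation may spread to O8 or to both oxygens, or the neighbouring phenoxide may add to the alkyne of the first-formed ether, so that the O8a mono-ether is not obtained cleanly.
 Fallback: the pyran ring is closed from carbon, so the two oxygens need not be told apart. The path sets out from 13 and comes back at 17. Catechol 13 is heated with 3-methylbut-2-enal and ethylenediammonium diacetate in xylene (amine-catalysed phenol–enal chromene annulation). Attack is possible only from C4a, the one free position ortho to a hydroxyl, and gives methyl 3-[3,4-dihydroxy-5-(1-hydroxy-3-methylbut-2-enyl)-2-(3-methylbut-2-enyl)phenyl]propanoate F7. F7 loses water to o-quinone methide 16, which closes to 17 by the same oxa-6π step as in step 10.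

3. Step 7. The magnesium-chelated formyl group may be attacked by the neighbouring prenyl alkene (Prins or carbonyl-ene closure to an indane), or iodide may also cleave the methyl ester.
 Fallback: the methyl ether is removed by SN2 attack of a thiolate without any Lewis acid, and the ester cleavage is accepted. The path sets out from 10 and comes back at 11. Heating 10 with NaSEt in DMF (100 °C) removes both O-methyl groups and gives, after acidification, 3-[3-formyl-4-hydroxy-2-(3-methylbut-2-enyl)phenyl]propanoic acid F8. Its carboxylate is re-esterified selectively with MeI and KHCO3 in DMF (the hydrogen-bonded phenol is not alkylated) to give 11.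

**Further compounds**

F1 | step 6 | methyl 3-(4-methoxyphenyl)propanoate | COc1ccc(CCC(=O)OC)cc1
F2 | step 6 | methyl 3-(3-formyl-4-methoxyphenyl)propanoate | COc1ccc(CCC(=O)OC)cc1C=O
F3 | step 6 | methyl 3-(3-formyl-4-hydroxyphenyl)propanoate | COC(=O)CCc1ccc(O)c(C=O)c1
F4 | step 6 | methyl 3-[3-formyl-4-(2-methylbut-3-yn-2-yloxy)phenyl]propanoate | COC(=O)CCc1ccc(OC(C)(C)C#C)c(C=O)c1
F5 | step 6 | methyl 3-[3-(formyloxy)-4-(2-methylbut-3-yn-2-yloxy)phenyl]propanoate | COC(=O)CCc1ccc(OC(C)(C)C#C)c(OC=O)c1
F6 | step 6 | methyl 3-[3-hydroxy-4-(2-methylbut-3-yn-2-yloxy)phenyl]propanoate | COC(=O)CCc1ccc(OC(C)(C)C#C)c(O)c1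
F7 | step 9 | methyl 3-[3,4-dihydroxy-5-(1-hydroxy-3-methylbut-2-enyl)-2-(3-methylbut-2-enyl)phenyl]propanoate (racemic) | COC(=O)CCc1cc(C(O)C=C(C)C)c(O)c(O)c1CC=C(C)C
F8 | step 7 | 3-[3-formyl-4-hydroxy-2-(3-methylbut-2-enyl)phenyl]propanoic acid | OC(=O)CCc1ccc(O)c(C=O)c1CC=C(C)C
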